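**Strategy**

Everything rests on the methylcyclohexene ring: its olefin C1″(CH3)=C2″H adjoins three contiguous stereocentres, C3″ (bonded to flavanone C8), C4″ (aroyl) and C5″ (resorcinol ring), the signature of a Diels–Alder adduct of an (E)-aryl diene and a 2′-hydroxychalcone. The fragile diene is never isolated: in one flask a Stille coupling of an (E)-alkenylstannane on flavanone C8 with 2-bromopropene creates the C1″–C2″ bond, and the diene is trapped by the chalcone bound to a chiral VANOL–boron Lewis acid, which forms C3″–C4″ and C5″–C6″ endo and sets all three ring stereocentres. Both partners come from one iodochalcone.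

Key step: step 12

Remark: the VANOL–boron promoter is made from the ligand enantiomer that gives the (3″S,4″R,5″S) ring; the ligand alone controls the sense of induction, which the first run will show.

**Route**

Step 1
Reactants: 1 2,4-dihydroxyacetophenone
Product: 2 1-(2,4-dihydroxy-3-iodophenyl)ethanone
Conditions: I2 (0.4 equiv), HIO3 (0.2 equiv), EtOH/H2O, rt to 40 °C
Reagents that add atoms: iodine, [I][I]; iodic acid, OI(=O)=O
Why: Electrophilic aromatic iodination, in which HIO3 reoxidises iodide so that water is the only co-product, should go to C3 because this position is ortho to both hydroxyl groups.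

Step 2
Reactants: 2 1-(2,4-dihydroxy-3-iodophenyl)ethanone
Product: 3 1-[2-hydroxy-3-iodo-4-(methoxymethoxy)phenyl]ethanone
Conditions: MOMCl (1.1 equiv), K2CO3, acetone, 0 °C to rt
Reagents that add atoms: chloromethyl methyl ether, COCCl
Why: Williamson-type O-alkylation should take the more acidic 4-OH, since the 2-OH is held in a hydrogen bond to the ketone and flanked by iodine.

Step 3
Reactants: 4 2,4-dihydroxybenzaldehyde
Product: 5 2,4-bis(methoxymethoxy)benzaldehyde
Conditions: MOMCl (3 equiv), K2CO3, acetone, reflux
Reagents that add atoms: chloromethyl methyl ether, COCCl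
Why: Exhaustive Williamson-type O-alkylation with excess reagent at reflux also covers the hydrogen-bonded 2-OH and removes the phenoxides that would deactivate the aldehyde in the next step.

Step 4
Reactants: 3 1-[2-hydroxy-3-iodo-4-(methoxymethoxy)phenyl]ethanone, 5 2,4-bis(methoxymethoxy)benzaldehyde
Product: 6 (E)-3-[2,4-bis(methoxymethoxy)phenyl]-1-[2-hydroxy-3-iodo-4-(methoxymethoxy)phenyl]prop-2-en-1-one
Conditions: KOH (50% aq.), EtOH, rt
Reagents that add atoms: none
Why: Claisen–Schmidt condensation (aldol addition then E1cB dehydration) should give the E enone under thermodynamic control, and the acetals and the aryl iodide are stable to base.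

Step 5
Reactants: 6 (E)-3-[2,4-bis(methoxymethoxy)phenyl]-1-[2-hydroxy-3-iodo-4-(methoxymethoxy)phenyl]prop-2-en-1-one
Product: 7 (E)-1-(2,4-dihydroxy-3-iodophenyl)-3-(2,4-dihydroxyphenyl)prop-2-en-1-one
Conditions: 3 M HCl, MeOH, rt to 40 °C, dark
Reagents that add atoms: none
Why: Acid-catalysed methanolysis of the three methoxymethyl acetals, run cold and in the dark to hold back E/Z isomerisation and flavylium formation, is done here because no acid can be used once the cycloadduct exists.

Step 6
Reactants: 7 (E)-1-(2,4-dihydroxy-3-iodophenyl)-3-(2,4-dihydroxyphenyl)prop-2-en-1-one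
Product: 8 4-[(E)-3-(4-acetoxy-2-hydroxy-3-iodophenyl)-3-oxoprop-1-enyl]-1,3-phenylene diacetate
Conditions: Ac2O (3.2 equiv), pyridine, CH2Cl2, 0 °C
Reagents that add atoms: acetic anhydride, CC(=O)OC(C)=O
Why: Chemoselective O-acetylation should spare the 2′-OH, which is hydrogen-bonded to the ketone and flanked by iodine, and this free phenol is the later anchor for boron.

Step 7
Reactants: 8 4-[(E)-3-(4-acetoxy-2-hydroxy-3-iodophenyl)-3-oxoprop-1-enyl]-1,3-phenylene diacetate, 9 tributyl(3-methylbut-2-en-1-yl)stannane
Product: 10 4-[(E)-3-[4-acetoxy-2-hydroxy-3-(3-methylbut-2-en-1-yl)phenyl]-3-oxoprop-1-enyl]-1,3-phenylene diacetate (dienophile)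
Conditions: Pd(PPh3)4 (5 mol%), DMF, 80 °C
Reagents that add atoms: none
Why: Stille cross-coupling of the aryl iodide should transfer the prenyl group through its less hindered CH2 terminus under neutral conditions that leave the acetates, the free phenol and the enone untouched.

Step 8
Reactants: 7 (E)-1-(2,4-dihydroxy-3-iodophenyl)-3-(2,4-dihydroxyphenyl)prop-2-en-1-one
Product: 11 rac-2-(2,4-dihydroxyphenyl)-7-hydroxy-8-iodochroman-4-one
Conditions: NaOAc, EtOH/H2O, reflux
Reagents that add atoms: none
Why: Chalcone–flavanone isomerisation (6-endo-trig intramolecular oxa-Michael addition of the 2′-phenol) under weak base gives the racemic flavanone with iodine at C8, and unreacted 7 can be recycled.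

Step 9
Reactants: 11 rac-2-(2,4-dihydroxyphenyl)-7-hydroxy-8-iodochroman-4-one
Product: 12 rac-4-(7-acetoxy-8-iodo-4-oxochroman-2-yl)-1,3-phenylene diacetate
Conditions: Ac2O (4 equiv), pyridine, rt
Reagents that add atoms: acetic anhydride, CC(=O)OC(C)=O
Why: Exhaustive O-acetylation under mild amine conditions should not open the flavanone ring, and it makes the ketone more electrophilic for the resolution.

Step 10
Reactants: 12 rac-4-(7-acetoxy-8-iodo-4-oxochroman-2-yl)-1,3-phenylene diacetate
Product: 13 4-[(2S)-7-acetoxy-8-iodo-4-oxochroman-2-yl]-1,3-phenylene diacetate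
Conditions: RhCl(Cp*)[(R,R)-TsDPEN] (1 mol%), HCO2H/Et3N (5:2), EtOAc, rt, stopped just past half conversion
Reagents that add atoms: none
Why: Kinetic resolution by asymmetric transfer hydrogenation: the (R,R)-catalyst should deliver hydride anti to the C2 aryl group only in the (2R)-enantiomer, which is reduced to the cis-flavan-4-ol, so the slow-reacting (2S)-ketone is recovered and separated.

Step 11
Reactants: 13 4-[(2S)-7-acetoxy-8-iodo-4-oxochroman-2-yl]-1,3-phenylene diacetate, 14 (E)-1,2-bis(tributylstannyl)ethene
Product: 15 4-[(2S)-7-acetoxy-4-oxo-8-[(E)-2-(tributylstannyl)ethenyl]chroman-2-yl]-1,3-phenylene diacetate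
Conditions: 14 (3 equiv), Pd(PPh3)4 (5 mol%), toluene, 90 °C
Reagents that add atoms: none
Why: Stille cross-coupling of the aryl iodide with one tin terminus proceeds with retention of the E geometry under neutral conditions that do not touch C2, and the excess of 14 suppresses double arylation.

Step 12
Reactants: 15 4-[(2S)-7-acetoxy-4-oxo-8-[(E)-2-(tributylstannyl)ethenyl]chroman-2-yl]-1,3-phenylene diacetate, 16 2-bromopropene, 10 4-[(E)-3-[4-acetoxy-2-hydroxy-3-(3-methylbut-2-en-1-yl)phenyl]-3-oxoprop-1-enyl]-1,3-phenylene diacetate
Product: 18 hexaacetate of the target (only the phenol ortho to the ketone on the prenylated ring free), via flavanone diene 17 (not isolated)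
Conditions: 16 (3 equiv), Pd2(dba)3 (2.5 mol%), AsPh3 (20 mol%), THF, 50 °C, sealed tube; then rt, premixed THF solution of 10 (1.1 equiv), BH3·THF, AcOH and VANOL (1.2 equiv each, ligand antipode giving the (3″S,4″R,5″S) ring), rt; aqueous work-up
Reagents that add atoms: none
Why: First a Stille coupling (oxidative addition of 16 to zerovalent palladium, tin-to-palladium transfer of the alkenyl group with retention, reductive elimination) creates the C1″–C2″ σ-bond and gives the (E)-diene 17; then 17 adds to 10, whose 2′-phenoxide and ketone oxygen chelate the boron of the acyloxyborane made from BH3·THF, AcOH and VANOL, in a concerted Diels–Alder reaction that forms C3″–C4″ and C5″–C6″ and turns C1″–C2″ into the ring olefin. The closest known reaction types are the domino Stille coupling/Diels–Alder sequence and the chiral boron-promoted cycloaddition of 2′-hydroxychalcones with 1-aryl dienes. The cyclohexene ring is closed by an intermolecular, suprafacial [4+2] cycloaddition. C4″ and C5″ should come out trans because the (E)-enone geometry is transferred, C3″ cis to the aroyl group because the chelated carbonyl lies endo to the (E)-diene, and the absolute configuration (3″S,4″R,5″S) is imposed by the VANOL ligand, which shields one face of the chelated enone, the distant C2 centre of the flavanone playing no part. The step needs regio-, endo and facial selectivity: the donor aryl group at the diene terminus and the methyl group at its 3-position both direct the aryl-bearing carbon to the enone α-carbon, the boron chelate secures endo and facial control, and finishing the coupling before the boron complex is added keeps the acid-sensitive stannane away from AcOH.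

Step 13
Reactants: 18 hexaacetate of the target (only the phenol ortho to the ketone on the prenylated ring free)
Product: 19 target compound CNP0157992.1
Conditions: NaHCO3, MeOH, rt, argon
Reagents that add atoms: none
Why: Base-catalysed transesterification of the six aryl acetates to methyl acetate under nearly neutral conditions is chosen because acid would close the ketone with its two flanking phenols to a ketal and stronger base would open the flavanone (retro-oxa-Michael) or epimerise C4″, so no stereocentre should be touched.

**Compound list**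

1 | 2,4-dihydroxyacetophenone | CC(=O)c1ccc(O)cc1O | starting material
2 | 1-(2,4-dihydroxy-3-iodophenyl)ethanone | Ic1c(O)ccc(C(C)=O)c1O | intermediate
3 | 1-[2-hydroxy-3-iodo-4-(methoxymethoxy)phenyl]ethanone | Ic1c(OCOC)ccc(C(C)=O)c1O | intermediate
4 | 2,4-dihydroxybenzaldehyde | O=Cc1ccc(O)cc1O | starting material
5 | 2,4-bis(methoxymethoxy)benzaldehyde | COCOc1ccc(C=O)c(OCOC)c1 | intermediate
6 | (E)-3-[2,4-bis(methoxymethoxy)phenyl]-1-[2-hydroxy-3-iodo-4-(methoxymethoxy)phenyl]prop-2-en-1-one | Ic1c(OCOC)ccc(C(=O)/C=C/c2ccc(OCOC)cc2OCOC)c1O | intermediate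
7 | (E)-1-(2,4-dihydroxy-3-iodophenyl)-3-(2,4-dihydroxyphenyl)prop-2-en-1-one | Ic1c(O)ccc(C(=O)/C=C/c2ccc(O)cc2O)c1O | intermediate
8 | 4-[(E)-3-(4-acetoxy-2-hydroxy-3-iodophenyl)-3-oxoprop-1-enyl]-1,3-phenylene diacetate | Ic1c(OC(C)=O)ccc(C(=O)/C=C/c2ccc(OC(C)=O)cc2OC(C)=O)c1O | intermediate
9 | tributyl(3-methylbut-2-en-1-yl)stannane | CCCC[Sn](CCCC)(CCCC)CC=C(C)C | starting material
10 | 4-[(E)-3-[4-acetoxy-2-hydroxy-3-(3-methylbut-2-en-1-yl)phenyl]-3-oxoprop-1-enyl]-1,3-phenylene diacetate (dienophile) | CC(C)=CCc1c(OC(C)=O)ccc(C(=O)/C=C/c2ccc(OC(C)=O)cc2OC(C)=O)c1O | intermediate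
11 | rac-2-(2,4-dihydroxyphenyl)-7-hydroxy-8-iodochroman-4-one | Ic1c(O)ccc2c1OC(c1ccc(O)cc1O)CC2=O | intermediate
12 | rac-4-(7-acetoxy-8-iodo-4-oxochroman-2-yl)-1,3-phenylene diacetate | Ic1c(OC(C)=O)ccc2c1OC(c1ccc(OC(C)=O)cc1OC(C)=O)CC2=O | intermediate
13 | 4-[(2S)-7-acetoxy-8-iodo-4-oxochroman-2-yl]-1,3-phenylene diacetate | Ic1c(OC(C)=O)ccc2c1O[C@H](c1ccc(OC(C)=O)cc1OC(C)=O)CC2=O | intermediate
14 | (E)-1,2-bis(tributylstannyl)ethene | CCCC[Sn](CCCC)(CCCC)/C=C/[Sn](CCCC)(CCCC)CCCC | starting material
15 | 4-[(2S)-7-acetoxy-4-oxo-8-[(E)-2-(tributylstannyl)ethenyl]chroman-2-yl]-1,3-phenylene diacetate | CCCC[Sn](CCCC)(CCCC)/C=C/c1c(OC(C)=O)ccc2c1O[C@H](c1ccc(OC(C)=O)cc1OC(C)=O)CC2=O | intermediate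
16 | 2-bromopropene | CC(Br)=C | starting material
17 | 4-[(2S)-7-acetoxy-8-[(1E)-3-methylbuta-1,3-dien-1-yl]-4-oxochroman-2-yl]-1,3-phenylene diacetate (flavanone diene, not isolated) | C=C(C)/C=C/c1c(OC(C)=O)ccc2c1O[C@H](c1ccc(OC(C)=O)cc1OC(C)=O)CC2=O | intermediate
18 | hexaacetate of the target: all phenols acetylated except the one ortho to the ketone on the prenylated ring; (2S,3″S,4″R,5″S) | CC(C)=CCc1c(OC(C)=O)ccc(C(=O)[C@H]2[C@@H](c3c(OC(C)=O)ccc4c3O[C@H](c3ccc(OC(C)=O)cc3OC(C)=O)CC4=O)C=C(C)C[C@@H]2c2ccc(OC(C)=O)cc2OC(C)=O)c1O | intermediate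
19 | CNP0157992.1, (2S)-flavanone joined at C8 to the (3″S,4″R,5″S)-methylcyclohexene | CC(C)=CCc1c(O)ccc(C(=O)[C@H]2[C@@H](c3c(O)ccc4c3O[C@H](c3ccc(O)cc3O)CC4=O)C=C(C)C[C@@H]2c2ccc(O)cc2O)c1O | target

**Count**

Total steps: 13. Longest linear sequence: 10 steps (steps 1, 2, 4, 5, 8, 9, 10, 11, 12, 13).

**Steps most likely to fail**

1. Step 12. The alkenylstannane may be lost to protodestannylation or homocoupling during the coupling. Tin halide and palladium residues may also compete with the chiral boron promoter for the chalcone and erode endo and facial selectivity. The fallback sets out from 13 and separates the two events. Stille coupling of 13 with (E)-tributyl(3-methylbuta-1,3-dien-1-yl)stannane (C=C(C)/C=C/[Sn](CCCC)(CCCC)CCCC; Pd2(dba)3, AsPh3, THF, 50 °C) gives diene 17, which is freed from tin by rapid chromatography on silica doped with KF. It is then combined in a separate flask with the premixed complex of 10, BH3·THF, AcOH and VANOL, and the route is rejoined at 18 (no new compound; F0). The same ring bonds are then made in two operations instead of one.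

2. Step 10. The rate difference between the two enantiomers may be too small, because the ortho-acetoxy aryl group at C2 and the iodine at C8 can disturb the preferred half-chair. The acetates may also be partly lost to the amine–formate medium. The fallback sets out from 12 and replaces catalysis by physical resolution: preparative supercritical-fluid chromatography on an amylose tris(3,5-dimethylphenylcarbamate) phase. The (2S)-enantiomer is collected and the route is rejoined at 13 (no new compound; F0).

3. Step 8. Conversion may stall because the phenol-rich chalcone is a poor Michael acceptor and the chalcone–flavanone equilibrium is unfavourable; oxidative darkening may add to the loss. The fallback sets out from 6 and cyclises before deprotection. NaOAc in refluxing EtOH should convert 6 into rac-2-[2,4-bis(methoxymethoxy)phenyl]-8-iodo-7-(methoxymethoxy)chroman-4-one F1, and 3 M HCl in MeOH then removes the three acetals and rejoins the route at 11.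

Further compounds
F0 | step 12 | none | none
F0 | step 10 | none | none
F1 | step 8 | rac-2-[2,4-bis(methoxymethoxy)phenyl]-8-iodo-7-(methoxymethoxy)chroman-4-one | Ic1c(OCOC)ccc2c1OC(c1ccc(OCOC)cc1OCOC)CC2=O
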